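Numbering (lindenane): cyclopropane C1–C2–C3; ring A = C1, C3, C4, C5, C10; ring B = C5–C10; butenolide ring C = C7, C8, O, C12, C11; primes mark the second half. The cyclobutane C8–C9–C9′–C8′ comes last, from a [2+2] photodimerisation of two identical monomers across C8=C9.
Ring C of the monomer comes from a tricyclic 7,9-dione: C7–C11 by coupling at a C7 enol triflate, the oxygen on C8 by dienolate hydroxylation, and the C9 carbonyl leaves as the C8=C9 alkene.
Key disconnection: C5–C10 and C7–C8 together. Rings A and B close in one base-mediated Michael/Claisen cascade of a monocyclic keto dienoate.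
Enabling feature: in ring B, C8 and C10 both flank C9, and C5 and C7 both flank C6. One ketone at C9 makes C10 and C8 nucleophilic, and one enoate C5=C6–C7(=O) makes C5 and C7 electrophilic. The cis-cyclopropane C1–C2–C3 holds both arms in reach, and C4=C15 is already in place.
Ring order: cyclopropane, then A + B, then C, then cyclobutane. The precursor is built from epoxybutane, acetylide, CH2I2 and a bromodienoate.

Key step: step 7

Remark on the chemistry: (2R,3R)-2,3-dimethyloxirane is taken as purchasable in enantiopure form; otherwise it is one known operation from commercial (2R,3R)-butane-2,3-diol.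

Step 1
Reactants: 1 (2R,3R)-2,3-dimethyloxirane; 2 lithium acetylide–ethylenediamine complex
Product: 3 (2R,3R)-3-methylpent-4-yn-2-ol
Conditions: DMSO, 15 °C to rt; H2O
Reagents that add atoms: none
Why: SN2 alkynylation of the C2-symmetric trans-epoxide inverts the attacked carbon, so the methyl-bearing carbon (future C10) should be obtained as one configuration and serves later as the only control element.

Step 2
Reactants: 3 (2R,3R)-3-methylpent-4-yn-2-ol
Product: 6 (2R,3R,4Z)-3-methyl-5-(4,4,5,5-tetramethyl-1,3,2-dioxaborolan-2-yl)pent-4-en-2-ol, via O-boryl alkynol 4 (not isolated), via O-boryl alkenylboronate 5 (not isolated)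
Conditions: HBpin (2.2 equiv), [Rh(cod)Cl]2 (cat.), P(i-Pr)3 (cat.), Et3N, cyclohexane, rt; H2O work-up
Reagents that add atoms: pinacolborane, [H]B1OC(C)(C)C(C)(C)O1
Why: Rh-catalysed trans-hydroboration of a terminal alkyne (vinylidene pathway) should give the Z-alkenylboronate, while the first equivalent of borane only caps the OH as a borate that water removes again.

Step 3
Reactants: 6 (2R,3R,4Z)-3-methyl-5-(pinacolboryl)pent-4-en-2-ol
Product: 7 (2R,3R)-3-[(1R,2S)-2-(4,4,5,5-tetramethyl-1,3,2-dioxaborolan-2-yl)cyclopropyl]butan-2-ol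
Conditions: Et2Zn, CH2I2, CH2Cl2, −15 °C to rt; aq. NH4Cl
Reagents that add atoms: diiodomethane, ICI
Why: In this hydroxyl-directed Simmons–Smith cyclopropanation, A(1,3) strain of the Z-alkene holds H-10 in the alkene plane and the zinc alkoxide on C9 delivers CH2 to the face it occupies, which should set C1 and C3, cis by stereospecific syn addition.

Step 4
Reactants: 8 2-bromoprop-2-enal; 9 methyl (triphenyl-λ5-phosphanylidene)acetate
Product: 10 methyl (2E)-4-bromopenta-2,4-dienoate
Conditions: CH2Cl2, 0 °C to rt
Reagents that add atoms: none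
Why: A Wittig olefination with a stabilised ylide should give the E-enoate and leave the vinylic C–Br bond untouched.

Step 5
Reactants: 7 cyclopropylboronate; 10 methyl (2E)-4-bromopenta-2,4-dienoate
Product: 11 methyl (2E)-4-{(1S,2R)-2-[(2R,3R)-3-hydroxybutan-2-yl]cyclopropyl}penta-2,4-dienoate
Conditions: Pd(dppf)Cl2 (cat.), Cs2CO3, THF–H2O, 60 °C
Reagents that add atoms: none
Why: Suzuki–Miyaura coupling of a cyclopropylboronate with an alkenyl bromide proceeds with retention at the cyclopropyl carbon, so C3 and the cis relationship are kept while C3–C4 forms with C4=C15 in place.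

Step 6
Reactants: 11 hydroxy dienoate
Product: 12 methyl (2E)-4-{(1S,2R)-2-[(2R)-3-oxobutan-2-yl]cyclopropyl}penta-2,4-dienoate
Conditions: Dess–Martin periodinane, CH2Cl2, 0 °C to rt
Reagents that add atoms: none
Why: This neutral hypervalent-iodine oxidation of the secondary alcohol to the C9 ketone should spare the diene, the ester and the vinylcyclopropane.

Step 7
Reactants: 12 keto dienoate
Product: 14 (1R,3S,5S,10S)-11,12,13-trinorlinden-4(15)-ene-7,9-dione, via Michael adduct 13 (not isolated)
Conditions: t-BuOK (2 equiv), t-BuOH–THF, high dilution, −20 °C to rt; then 1 M HCl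
Reagents that add atoms: none
Why: Under equilibrating conditions the more substituted enolate (C10=C9–O−) adds to C5 of the E-enoate (Michael), proton transfer gives the C8 enolate, this is acylated by the C7 ester (Claisen), and the product is drained as its 1,3-diketonate, the irreversible sink of the cascade. The closest known reaction type is the consecutive Michael–Claisen synthesis of cyclohexane-1,3-diones from ketones and enoates, here made doubly intramolecular, together with trans-selective intramolecular Michael closures of cyclopentanes. Ring A closes 5-(enolexo)-exo-trig through C5–C10 and ring B closes 6-(enolexo)-exo-trig through C7–C8. The old configuration at C10 is erased in the planar enolate and the new one is set by the cis-cyclopropane, because the bulky C9(O−)CH3 terminus sits in the open sector next to H-1, anti to C2H2, so that CH3-14 ends syn to C2. At C5 the enoate reacts through the face that places C6 antiperiplanar to C9 in an open, solvated potassium transition state, which puts H-5 trans to CH3-14. The step needs the C10 enolate rather than the C8 enolate (only C10 reaches a five-membered ring; the C8 enolate would need 7- or 9-membered rings and simply equilibrates), 1,4- rather than 1,6-addition (attack at C15 would be 5-endo), and an intact cyclopropane (a C3 carbanion would only be cross-conjugated, and the enolate [3,3] shift is polarity-mismatched and carries a Z substituent).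

Step 8
Reactants: 14 tricyclic 7,9-dione
Product: 15 (1R,3S,5S,10S)-7-(trifluoromethylsulfonyloxy)-11,12,13-trinorlindena-4(15),7-dien-9-one
Conditions: Tf2O, Et3N, CH2Cl2, −78 to 0 °C
Reagents that add atoms: triflic anhydride, O=S(=O)(OS(=O)(=O)C(F)(F)F)C(F)(F)F
Why: O-sulfonylation of the 1,3-dione (vinylogous acyl triflate formation) should occur at the oxygen on C7, because the oxygen on C9 is shielded by the quaternary C10.

Step 9
Reactants: 15 enol triflate; 16 methyl 2-bromopropanoate (racemic)
Product: 18 methyl (1R,3S,5S,10S)-9-oxolindena-4(15),7-dien-12-oate (C11 epimers), via Reformatsky reagent 17 (not isolated)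
Conditions: 16, Zn dust, THF, 40 °C; then 15, Pd2(dba)3 (cat.), XPhos (cat.), THF, 50 °C
Reagents that add atoms: zinc, [Zn] (stays only in 17)
Why: Pd-catalysed Negishi-type coupling of a Reformatsky reagent with the activated β-triflyloxy enone forms C7–C11, and the C11 configuration does not matter because that carbon becomes sp2 in the next step.

Step 10
Reactants: 18 enone ester
Product: 20 (1R,3S,5S,10S)-9-oxolindena-4(15),7(11)-dien-12,8-olide (C8 configurationally labile), via 8-hydroxy ester 19 (not isolated)
Conditions: KHMDS, THF, −78 °C; 2-(phenylsulfonyl)-3-phenyloxaziridine, −78 to 0 °C; AcOH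
Reagents that add atoms: 2-(phenylsulfonyl)-3-phenyloxaziridine, O=S(=O)(N1OC1c1ccccc1)c1ccccc1
Why: Deprotonation at C11 gives the extended dienolate, which should take up electrophilic oxygen (enolate hydroxylation) at the less hindered α-carbon C8 with shift of the alkene to C7=C11, and the C8 alkoxide lactonises on C12 while E/Z isomers equilibrate through the dienolate.

Step 11
Reactants: 20 keto butenolide
Product: 21 (1R,3S,5S,10S)-9-hydroxylindena-4(15),7(11)-dien-12,8-olide (C8/C9 isomers)
Conditions: NaBH4, CeCl3·7H2O, MeOH, −40 °C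
Reagents that add atoms: none
Why: Luche reduction should reduce the C9 ketone 1,2-selectively beside the butenolide, and the new centre is destroyed in the next step.

Step 12
Reactants: 21 hydroxy butenolide
Product: 23 (1R,3S,5S,10S)-lindena-4(15),7(11),8-trien-12,8-olide (chloranthalactone A), via 9-mesylate 22 (not isolated)
Conditions: MsCl, Et3N, CH2Cl2, 0 °C to rt
Reagents that add atoms: methanesulfonyl chloride, CS(=O)(=O)Cl (stays only in 22)
Why: After mesylation, E1cB elimination is easy because H-8 is the vinylogously acidic γ-proton of the butenolide, so all C8/C9 isomers should converge on the γ-alkylidenebutenolide.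

Step 13
Reactants: 23 chloranthalactone A (two molecules)
Product: 24 target CNP0265879.1, the C2-symmetric head-to-head anti dimer, (1R,3S,5S,8R,9S,10S) in each half
Conditions: hν (high-pressure Hg lamp, Pyrex), degassed hexane, rt
Reagents that add atoms: none
Why: In this [2+2] photodimerisation of the C8=C9 bonds, C9–C9′ bonding first gives the 1,4-diradical with both radicals at C8/C8′ stabilised by the butenolides (head-to-head), both partners react on the α face away from CH3-14 and C2H2, and the anti approach of two homochiral molecules should set C8, C9, C8′ and C9′.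

Compound list
1 | (2R,3R)-2,3-dimethyloxirane | C[C@H]1O[C@@H]1C | starting material
2 | lithium acetylide–ethylenediamine complex | [Li+].[C-]#C.NCCN | starting material
3 | (2R,3R)-3-methylpent-4-yn-2-ol | C#C[C@@H](C)[C@@H](C)O | intermediate
4 | O-pinacolboryl ether of 3 | C#C[C@@H](C)[C@@H](C)OB1OC(C)(C)C(C)(C)O1 | intermediate
5 | O-pinacolboryl ether of 6 | CC1(C)OB(/C=C\[C@@H](C)[C@@H](C)OB2OC(C)(C)C(C)(C)O2)OC1(C)C | intermediate
6 | (2R,3R,4Z)-3-methyl-5-(pinacolboryl)pent-4-en-2-ol | CC1(C)OB(/C=C\[C@@H](C)[C@@H](C)O)OC1(C)C | intermediate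
7 | (2R,3R)-3-[(1R,2S)-2-(pinacolboryl)cyclopropyl]butan-2-ol | CC1(C)OB([C@H]2C[C@H]2[C@@H](C)[C@@H](C)O)OC1(C)C | intermediate
8 | 2-bromoprop-2-enal | C=C(Br)C=O | starting material
9 | methyl (triphenyl-λ5-phosphanylidene)acetate | COC(=O)C=P(c1ccccc1)(c1ccccc1)c1ccccc1 | starting material
10 | methyl (2E)-4-bromopenta-2,4-dienoate | C=C(Br)/C=C/C(=O)OC | intermediate
11 | methyl (2E)-4-{(1S,2R)-2-[(2R,3R)-3-hydroxybutan-2-yl]cyclopropyl}penta-2,4-dienoate | C=C(/C=C/C(=O)OC)[C@H]1C[C@H]1[C@@H](C)[C@@H](C)O | intermediate
12 | methyl (2E)-4-{(1S,2R)-2-[(2R)-3-oxobutan-2-yl]cyclopropyl}penta-2,4-dienoate | C=C(/C=C/C(=O)OC)[C@H]1C[C@H]1[C@@H](C)C(C)=O | intermediate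
13 | methyl 2-[(1R,2S,3S,5S)-2-acetyl-2-methyl-4-methylidenebicyclo[3.1.0]hexan-3-yl]acetate | C=C1[C@H]2C[C@H]2[C@](C)(C(C)=O)[C@H]1CC(=O)OC | intermediate
14 | (1R,3S,5S,10S)-11,12,13-trinorlinden-4(15)-ene-7,9-dione | C=C1[C@H]2C[C@H]2[C@@]2(C)[C@H]1CC(=O)CC2=O | intermediate
15 | 7-triflyloxy-11,12,13-trinorlindena-4(15),7-dien-9-one | C=C1[C@H]2C[C@H]2[C@@]2(C)[C@H]1CC(OS(=O)(=O)C(F)(F)F)=CC2=O | intermediate
16 | methyl 2-bromopropanoate | CC(Br)C(=O)OC | starting material
17 | bromo(1-methoxy-1-oxopropan-2-yl)zinc | COC(=O)C(C)[Zn]Br | intermediate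
18 | methyl 9-oxolindena-4(15),7-dien-12-oate (C11 epimers) | C=C1[C@H]2C[C@H]2[C@@]2(C)[C@H]1CC(C(C)C(=O)OC)=CC2=O | intermediate
19 | methyl 8-hydroxy-9-oxolindena-4(15),7(11)-dien-12-oate | C=C1[C@H]2C[C@H]2[C@@]2(C)[C@H]1CC(=C(C)C(=O)OC)C(O)C2=O | intermediate
20 | 9-oxolindena-4(15),7(11)-dien-12,8-olide (C8 labile) | C=C1[C@H]2C[C@H]2[C@@]2(C)[C@H]1CC1=C(C)C(=O)OC1C2=O | intermediate
21 | 9-hydroxylindena-4(15),7(11)-dien-12,8-olide (C8/C9 isomers) | C=C1[C@H]2C[C@H]2[C@@]2(C)[C@H]1CC1=C(C)C(=O)OC1C2O | intermediate
22 | 9-mesyloxylindena-4(15),7(11)-dien-12,8-olide | C=C1[C@H]2C[C@H]2[C@@]2(C)[C@H]1CC1=C(C)C(=O)OC1C2OS(C)(=O)=O | intermediate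
23 | chloranthalactone A, (1R,3S,5S,10S)-lindena-4(15),7(11),8-trien-12,8-olide | C=C1[C@H]2C[C@H]2[C@@]2(C)[C@H]1CC1=C(C)C(=O)OC1=C2 | intermediate
24 | CNP0265879.1, head-to-head anti [2+2] dimer of 23 | C=C1[C@H]2C[C@H]2[C@@]2(C)[C@H]1CC1=C(C)C(=O)O[C@]13[C@H]2[C@H]1[C@@]2(C)[C@@H]4C[C@@H]4C(=C)[C@@H]2CC2=C(C)C(=O)O[C@@]213 | target

Total step count: 13. Longest linear sequence: 12 (steps 1–3 and 5–13).

Steps most likely to fail

Step 7. The Michael closure may become reversible before the Claisen step. The material could then drain through the faster-closing cis-fused or C10-epimeric manifolds (loss of control over the ring fusion), or the C10 enolate could be lost to cyclopropane opening. The fallback sets out from 12 and separates the two bond formations under irreversible, non-anionic conditions. Thermodynamic silylation (TMSI, hexamethyldisilazane, below 0 °C) gives the tetrasubstituted silyl enol ether F1. This is closed at −78 °C by a Lewis-acid Mukaiyama–Michael reaction (TiCl4 or catalytic Tf2NH) to the keto ester 13, now isolated and freed of minor diastereomers. A separate Dieckmann-type closure with LiHMDS returns to the route at 14.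

Step 3. The homoallylic hydroxyl may direct only weakly, giving poor facial selectivity, and the electron-poor alkenylboronate may react sluggishly. The fallback sets out from 6 and replaces substrate direction by auxiliary control on boron. Transesterification with diethanolamine followed by mild acid hydrolysis gives the boronic acid F2. Condensation with N,N,N′,N′-tetramethyltartramide (whichever enantiomer reinforces the substrate bias) gives the chiral dioxaborolane F3. Simmons–Smith cyclopropanation then gives the cyclopropylboronate F4, and exchange with pinacol returns to the route at 7.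

Step 10. Oxygen transfer may go to C11 instead of C8, or the E-configured hydroxy ester may fail to isomerise and lactonise. The fallback sets out from 18 and reverses the order of reduction and oxygenation. Luche reduction gives the allylic alcohol F5. Hydroxyl-directed epoxidation (VO(acac)2, t-BuOOH) then touches only C7=C8 and not C4=C15, giving the epoxy alcohol F6. DBU removes H-11, the epoxide opens at C7 to give C7=C11, and the C8 alkoxide lactonises, which returns to the route at 21.

Further compounds
F1 | step 7 | methyl (2E)-4-{(1S,2R)-2-[3-(trimethylsilyloxy)but-2-en-2-yl]cyclopropyl}penta-2,4-dienoate | C=C(/C=C/C(=O)OC)[C@H]1C[C@H]1C(C)=C(C)O[Si](C)(C)C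
F2 | step 3 | [(1Z,3R,4R)-4-hydroxy-3-methylpent-1-en-1-yl]boronic acid | OB(O)/C=C\[C@@H](C)[C@@H](C)O
F3 | step 3 | 2-[(1Z,3R,4R)-4-hydroxy-3-methylpent-1-en-1-yl]-N,N,N′,N′-tetramethyl-1,3,2-dioxaborolane-trans-4,5-dicarboxamide (tartramide handedness not shown here or in F4) | CN(C)C(=O)C1OB(/C=C\[C@@H](C)[C@@H](C)O)OC1C(=O)N(C)C
F4 | step 3 | 2-{(1S,2R)-2-[(2R,3R)-3-hydroxybutan-2-yl]cyclopropyl}-N,N,N′,N′-tetramethyl-1,3,2-dioxaborolane-trans-4,5-dicarboxamide | CN(C)C(=O)C1OB([C@H]2C[C@H]2[C@@H](C)[C@@H](C)O)OC1C(=O)N(C)C
F5 | step 10 | methyl 9-hydroxylindena-4(15),7-dien-12-oate | C=C1[C@H]2C[C@H]2[C@@]2(C)[C@H]1CC(C(C)C(=O)OC)=CC2O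
F6 | step 10 | methyl 7,8-epoxy-9-hydroxylinden-4(15)-en-12-oate | C=C1[C@H]2C[C@H]2[C@@]2(C)[C@H]1CC1(C(C)C(=O)OC)OC1C2O
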